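## The problem

Target **29** is a trans-fused labdane-type decalin acid. Labdane numbering is used throughout: ring A = C1–C5 and C10, ring B = C5–C10, chain C11–C15 on C9. Six of its seven stereocentres are contiguous around the bicycle (C2, C3, C4, C5, C10, C9); the seventh, C13, lies in a flexible chain out of reach of any ring centre and has to be bought with the chain. Within the bicycle the centres can steer one another: C5 can direct the quaternary C10, and the axial C10 methyl then shields one face of both rings. Ring A is the dense part: a cis-2,3-diol on the face anti to the C10 methyl, acetylated only at the equatorial C2 oxygen, beside a quaternary C4 with an equatorial methyl and an axial formyl group (C19) syn to the C10 methyl. The functional groups are fragile together. The C3 hydroxyl and the C19 formyl form a β-hydroxy aldehyde open to retro-aldol cleavage in base, the monoacetate migrates or is lost in base, the C7–C8 alkene can slip to C8–C9 in strong acid, and the C15 acid must be freed without touching any of these. Ring B needs the chain on C9 syn to the C10 methyl, at a centre that is allylic and flanked by a quaternary carbon. The enabling feature is that C2, C3 and C19 are all aldehyde-level carbons once the diol is read as a pinacol, and that C3 and C19 both sit on C4. A C4 bearing two formyl groups is not stereogenic, so reductive coupling of a C2 aldehyde with one of them closes ring A and creates C2, C3 and C4 in one event.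

## Retrosynthesis

**Acetate and masking groups, 29 ⇒ 28 ⇒ 26.** The C2–O acetyl bond is cut first. An acetate carried through the route would not survive the ylide, fluoride and hydroxide used earlier, whereas the equatorial C2 hydroxyl of dihydroxy acid **28** should be distinguishable from the axial, neopentyl C3 hydroxyl by rate alone. Acid **28** is the hydrolysis product of methyl ester **26**, in which the diol is an acetonide and C19 a dimethyl acetal. Base must come first, while O3 is still an ether and cannot start a retro-aldol, and acid second. Only chemoselectivity is asked of these forward steps.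

**C11–C12, 26 ⇒ 22 + 24.** The chain is cut between C11 and C12. A C9–C11 cut would need a carbon nucleophile at the hindered C9 carbonyl of **21** and then removal of a tertiary allylic oxygen with control of C9 and of the alkene position. A C12–C13 cut would disturb the chain stereocentre. The chosen cut gives diene **22**, whose exocyclic methylene is C11, and iodide **24**, which carries C12–C15 with C13 in place. Forward, hydroboration of **22** must put boron on C11 and hydrogen on C9 from the face anti to the C10 methyl, and borane **25** must then undergo an alkyl–alkyl Suzuki–Miyaura coupling with **24**.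

**Chain fragment, 24 ⇒ 23.** The C12–I bond is traced to the free carboxyl of half-ester **23**. Loss of CO2 with capture of iodine shortens the five-carbon diacid to the four carbons needed, and the stereocentre, which is not the reacting carbon, is untouched. The methyl ester of **23** becomes C15.

**Ring B adjustments, 22 ⇒ 21 ⇒ 20 ⇒ 19 ⇒ 17.** The C9=C11 bond is cut to enone **21** (a methylenation), the oxidised form of allylic alcohol **20** and of silyl ether **19**. Compound **19** differs from diol aldehyde **17** only by the acetonide and the C19 acetal. The C9 oxygen travels as a silyl ether because an enone would survive neither SmI2 nor the base of the earlier steps. The C19 formyl is masked as an acetal and not reduced and re-oxidised, which saves operations and lets one acid treatment at the end release it with the diol.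

**C2–C3, the key cut, 17 ⇒ 16.** Cutting the diol bond opens ring A and removes three stereocentres at once, leading to trialdehyde **16**. The neighbouring cuts are weaker. A C3–C4 aldol cut needs an acyclic quaternary C4 set beforehand. Dihydroxylation of a C2=C3 alkene would give the right diol face but again presupposes C4. In **16** C4 carries two identical formyl groups, so the only stereocentres are those of ring B. The forward reaction must couple the C2 aldehyde with one C4 formyl, give the cis-diol on the face anti to the C10 methyl, and leave the other formyl axial.

**C4–C3 and C4–C19, 16 ⇒ 15 ⇒ 14 ⇒ 11 + 12.** Trialdehyde **16** is the oxidation product of triol **15**, which comes from diol ester **14** by ester reduction. The two hydroxymethyl arms of **14** are traced to one aldehyde, **11**, and formaldehyde **12**: an aldol reaction installs the first carbon and a crossed Cannizzaro reduction makes both arms alike. This is simpler than any stepwise introduction, because the configuration of C4 in **11** no longer matters.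

**From the isopropenyl group, 11 ⇒ 10 ⇒ 8 ⇒ 7 ⇒ 6.** Aldehyde **11** is the oxidised anti-Markovnikov hydration product (**10**) of the isopropenyl group of silyl ether **8**. Compound **8** is the protected 1,2-reduction product (**7**) of enone **6**. The forward hydroboration has to choose the 1,1-disubstituted alkene over the trisubstituted ring alkene.

**C10–C1 and C10–C20, 6 ⇒ 3 + 4 and 3 ⇒ 1.** Both bonds to the quaternary C10 are enolate alkylations of (S)-carvone **1**, whose single stereocentre is C5 of the target. The order matters: methyl first (**3**), then the acetate arm from bromoacetate **4**, so that the larger electrophile enters anti to the isopropenyl group and fixes C10.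

## Roads not taken

**Alternative 1:** The cut is C5–C10 of ring B. Forward, ten-membered (Z,Z)-dienyl lactone **A1** is enolised and O-silylated (LDA, Me3SiCl), and a transannular [3,3] shift contracts it to ring B acid **A2**, with the carboxyl (C4) on C5 and methyl and (E)-propenyl (C1–C3) on C10.
- Merits: the quaternary C10 arises by a concerted, suprafacial shift with chirality transfer from the carbinol centre. The chain with C13 is present from the start, so no late sp3–sp3 coupling at C9 is needed. In that respect this road is better than the chosen one, which has to set against it a late hydroboration and coupling at a hindered centre, albeit with a strong facial bias.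
- Weak points: **A1** is itself costly, a medium ring with two Z alkenes and three stereocentres. Ring-constrained contractions of this kind usually pass through a boat-like transition state that places carboxyl and alkenyl cis, whereas **A2** needs them trans, so C5 would probably have to be epimerised. After the key step ring A is still unmade: C4 is a carboxyl carbon needing three new C–C bonds (to C3, C18, C19), C3 is an unfunctionalised methyl, and C1=C2 must be reduced at C1 and oxidised at C2.
- Comparison: the chosen plan obtains ring B from the chiral pool in two alkylations and spends its key step on ring A, where the stereochemical density lies.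

**Alternative 2:** The cuts are C1–C10 and C2–C3. Forward, Fe(acac)3 and PhSiH3 transfer a hydrogen atom to the exocyclic C10 methylene of ring B aldehyde **A3**. The tertiary C10 radical adds to methyl vinyl ketone **A4**, and the resulting enolate closes ring A onto the C3 aldehyde, giving decalin **A5** with C2 acetyl, C3 hydroxyl and C10 methyl.
- Merits: two C–C bonds, ring A, the quaternary C10 and two further stereocentres form in one operation on a fragment that already carries the chain. The C2 acetyl group is a latent acetoxy group, since a Baeyer–Villiger oxidation would convert it with retention. On paper the endgame is shorter than the chosen one, and in bond economy this road is better.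
- Weak points: **A3** contains the acyclic quaternary C4 stereocentre (methyl, silyloxymethyl, formyl) beside C5, and the C9 centre, all to be set before any ring exists to help. Hydrogen-atom transfer must choose the exocyclic alkene over C7=C8, and the radical must be trapped on the face that leaves the methyl axial. The aldol must give the axial C3 hydroxyl cis to the C2 substituent against retro-aldol equilibration. A peracid for the Baeyer–Villiger step would also epoxidise C7=C8.
- Comparison: the chosen plan sets against the better bond economy that C4 is not stereogenic until ring A closes, so no acyclic quaternary centre has to be controlled.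

**Alternative 3:** The cuts are C5–C6 and C9–C10. Forward, (E)-diene **A7**, made from (R)-citronellol **A6**, reacts with ethyl (E)-3-methyl-4-oxobut-2-enoate **A8** under a chiral oxazaborolidinium Lewis acid, formyl exo, to give ring B cycloadduct **A9** with C10 methyl and formyl (C1) and C5 ethoxycarbonyl (C4).
- Merits: convergent and catalytic. C5, C9 and C10 are set in one step, and the chain arrives with the diene. For ring B and C9 this is arguably the best construction, and better than the chosen plan's late C9 chemistry.
- Weak points: the alkyl group on the C9 terminus and the C8 methyl of **A7** direct the regiochemistry in opposite senses, and **A8** has acceptors on both alkene carbons. A trisubstituted dienophile must form a quaternary centre next to a substituted diene terminus with the less usual exo topology. After the cycloaddition ring A is untouched: C4 is again a carboxyl carbon three C–C bonds short, C1 needs a two-carbon extension, and the three ring A stereocentres remain.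
- Comparison: the chosen plan is linear and takes its ring B stereocentres from carvone, but its key step creates exactly the part that **A9** leaves open.

Key step: step 10

Remarks on the chemistry (assumptions):
- "Syn" and "anti" refer to the face of the six-membered ring or decalin relative to the C10 methyl.
- Compound **3** is taken forward as a mixture of C6 epimers (carvone numbering), and **9**, **10**, **11** and **13** as mixtures of C4 epimers. Both centres lose their stereogenicity later (steps 2 and 7), so their SMILES leave them undefined.
- Trialdehyde **16** is used crude and cold directly after work-up.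

## Steps

Step 1
Reactants: 1 (S)-carvone
Product: 3 6-methylcarvone (C6 epimers), via lithium enolate 2 (not isolated)
Conditions: LDA, THF, −78 °C; MeI, −78 → −20 °C
Reagents that add atoms: iodomethane, CI
Why: Kinetic deprotonation at the α′ carbon (C6 of carvone, the future C10) gives the cross-conjugated enolate 2, which is C-methylated (enolate alkylation); the epimer mixture is harmless because this centre is planarised again in step 2.

Step 2
Reactants: 3 6-methylcarvone; 4 tert-butyl bromoacetate
Product: 6 quaternary keto ester, via lithium enolate 5 (not isolated)
Conditions: LDA, THF, −78 °C; then 4, DMPU, −78 → 0 °C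
Reagents that add atoms: none
Why: Enolate alkylation of the tetrasubstituted enolate 5; the electrophile enters anti to the neighbouring isopropenyl group on C5, so the acetate arm (C1–C2) ends trans and the methyl (C20) cis to it, which is the C10 configuration of the target. Introducing the small group first and the large one second is the established way to set this centre on carvone.

Step 3
Reactants: 6 quaternary keto ester
Product: 7 allylic alcohol
Conditions: NaBH4, CeCl3·7H2O, MeOH, −40 → 0 °C
Reagents that add atoms: none
Why: Luche 1,2-reduction; hydride adds axially from the face opposite the axial C10 methyl and gives the pseudo-equatorial alcohol syn to that methyl, while the low temperature and the tert-butyl ester keep the γ-hydroxy ester from lactonising. The C9 centre is temporary, since it is re-oxidised in step 13.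

Step 4
Reactants: 7 allylic alcohol
Product: 8 silyl ether
Conditions: TBSOTf, 2,6-lutidine, CH2Cl2, −78 → 0 °C
Reagents that add atoms: tert-butyldimethylsilyl triflate, CC(C)(C)[Si](C)(C)OS(=O)(=O)C(F)(F)F
Why: Silylation of a hindered secondary alcohol with the silyl triflate; at low temperature the hydroxyl reacts well before the tert-butyl ester is attacked.

Step 5
Reactants: 8 silyl ether
Product: 10 primary alcohol (C4 epimers), via B-alkyl-9-BBN borane 9 (not isolated)
Conditions: 9-BBN, THF, 0 °C → rt; then NaOH, H2O2, 0 °C
Reagents that add atoms: 9-borabicyclo[3.3.1]nonane, B1C2CCCC1CCC2 (retained only in 9); hydrogen peroxide, OO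
Why: Hydroboration–oxidation; 9-BBN adds to the 1,1-disubstituted isopropenyl alkene and leaves the trisubstituted ring alkene and the ester alone, placing oxygen on the terminal carbon. The new C4 centre is formed unselectively and is erased in step 7.

Step 6
Reactants: 10 primary alcohol
Product: 11 aldehyde (C4 epimers)
Conditions: Dess–Martin periodinane, NaHCO3, CH2Cl2, 0 °C → rt
Reagents that add atoms: none
Why: Dess–Martin oxidation of a primary alcohol under buffered, near-neutral conditions that the silyl ether and the tert-butyl ester tolerate.

Step 7
Reactants: 11 aldehyde; 12 formaldehyde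
Product: 14 1,3-diol ester, via hydroxymethyl aldehyde 13 (not isolated)
Conditions: 37% aq. HCHO (excess), KOH, 1,4-dioxane–H2O, rt
Reagents that add atoms: none
Why: Tollens condensation: the enolate of 11 adds to formaldehyde (aldol) to give 13, which has no α-hydrogen and is reduced by hydride transfer from a second formaldehyde (crossed Cannizzaro). C4 then carries two identical arms and is no longer stereogenic; the tert-butyl ester and the hindered silyl ether withstand aqueous hydroxide at room temperature.

Step 8
Reactants: 14 1,3-diol ester
Product: 15 triol
Conditions: LiAlH4, THF, 0 °C → rt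
Reagents that add atoms: none
Why: Hydride reduction of the tert-butyl ester to the primary alcohol (C2); the allylic silyl ether is inert.

Step 9
Reactants: 15 triol
Product: 16 trialdehyde
Conditions: (COCl)2, DMSO, CH2Cl2, −78 °C; Et3N, −78 → −20 °C; cold pH 7 buffer
Reagents that add atoms: none
Why: Threefold Swern oxidation; all three alcohols are activated as alkoxysulfonium salts before the amine is added, so no free β-hydroxy aldehyde meets base, and the geminal dialdehyde on C4 cannot enolise. The product is taken on at once because of the enolisable C2 aldehyde and the deformylation-prone 1,3-dialdehyde.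

Step 10
Reactants: 16 trialdehyde
Product: 17 decalin cis-2,3-diol with axial C19 formyl
Conditions: SmI2 (2.2 equiv, 0.1 M in THF, slow addition), t-BuOH (2 equiv), THF (0.01 M), −78 → −20 °C; aq. NH4Cl
Reagents that add atoms: none
Why: Divalent samarium transfers one electron to an aldehyde of 16 to give a ketyl; the oxophilic trivalent samarium of the ketyl binds a second formyl oxygen, the ketyl carbon adds to that carbonyl, and a second electron with protonation by t-BuOH gives the samarium diolate and, on work-up, the diol. The closest known reaction is the SmI2-mediated intramolecular pinacol coupling of 1,6-dialdehydes to cis-cyclohexane-1,2-diols. Ring A closes by 6-exo-trig addition of the ketyl carbon to the partner carbonyl, forming C2–C3. The cis relation of O2 and O3 follows from the samarium bridge between the two oxygens in the bond-forming transition state. The face is set by the axial C10 methyl: in the chair-like transition state the cis-diol with O2 equatorial and O3 axial, both anti to that methyl, is preferred because the other cis-diol would place O2 syn-axial to it. C4 becomes stereogenic through the choice of formyl: the one that reacts is the one that leaves the C4 methyl equatorial and the remaining formyl axial, since an axial methyl would meet the C10 methyl in a 1,3-diaxial contact that the smaller, flat formyl group largely avoids. The step needs 1,6-coupling to win over the geminal pair and over intermolecular coupling: the geminal formyls could only close a strained, reversibly formed three-membered diolate, neither can enolise, and high dilution with no more than 2.2 equivalents of SmI2 favours the six-membered ring and spares the C19 formyl.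

Step 11
Reactants: 17 decalin cis-2,3-diol with axial C19 formyl
Product: 19 acetonide dimethyl acetal, via acetonide aldehyde 18 (not isolated)
Conditions: 2,2-dimethoxypropane–MeOH (4:1), CSA (cat.), rt
Reagents that add atoms: 2,2-dimethoxypropane, COC(C)(C)OC
Why: Acid-catalysed acetal exchange: the cis-diol closes the five-membered acetonide first, and the hindered C19 formyl is then converted to its dimethyl acetal by the same reagent, which also scavenges water. The C2 oxygen is trans to C19, so no lactol can compete; partial loss of the silyl group would be harmless because it is removed in step 12.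

Step 12
Reactants: 19 acetonide dimethyl acetal
Product: 20 allylic alcohol
Conditions: TBAF, THF, 50 °C; aq. NH4Cl
Reagents that add atoms: none
Why: Fluoride cleavage of the silyl ether; both acetals are stable to the basic fluoride, and O3 is an ether, so no retro-aldol path exists.

Step 13
Reactants: 20 allylic alcohol
Product: 21 enone
Conditions: Dess–Martin periodinane, NaHCO3, CH2Cl2, rt
Reagents that add atoms: none
Why: Dess–Martin oxidation of the allylic alcohol to the conjugated C9 ketone; the bicarbonate buffer protects the acetals from the acetic acid formed.

Step 14
Reactants: 21 enone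
Product: 22 diene
Conditions: Ph3PCH3Br, KOtBu, toluene, rt → 90 °C
Reagents that add atoms: methyltriphenylphosphonium bromide, C[P+](c1ccccc1)(c1ccccc1)c1ccccc1.[Br-]
Why: Wittig methylenation under the forcing alkoxide conditions used for hindered ketones; the α′ carbon (C10) is quaternary, so only reversible γ-deprotonation can compete. The new methylene is C11.

Step 15
Reactants: 23 methyl hydrogen (R)-3-methylglutarate
Product: 24 methyl (S)-4-iodo-3-methylbutanoate
Conditions: PhI(OAc)2, I2, cyclohexane, hν (tungsten lamp), 70 °C
Reagents that add atoms: iodine, II
Why: Hunsdiecker-type iododecarboxylation: the acyl hypoiodite formed in the flask fragments to CO2 and a primary radical that is trapped by iodine. The stereocentre is not the radical carbon and keeps its geometry (the descriptor changes to S only through the priority rules).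

Step 16
Reactants: 22 diene; 24 methyl (S)-4-iodo-3-methylbutanoate
Product: 26 coupled methyl ester, via alkylborane 25 (not isolated)
Conditions: 9-BBN, THF, 0 °C → rt; then 24 (1.5 equiv), Pd(OAc)2 (cat.), PCy3 (cat.), K3PO4·H2O, THF, rt → 40 °C
Reagents that add atoms: 9-borabicyclo[3.3.1]nonane, B1C2CCCC1CCC2 (retained only in 25)
Why: Hydroboration puts boron on the terminal C11 of the exocyclic alkene and hydrogen on C9 from the face anti to the adjacent axial C10 methyl, which sets C9 with the chain syn to that methyl and leaves a homoallylic borane. The B-alkyl Suzuki–Miyaura alkyl–alkyl coupling with the primary iodide then forms C11–C12; the electron-rich bulky phosphine favours reductive elimination over β-hydride loss, and the hydrated phosphate activates boron without touching the methyl ester.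

Step 17
Reactants: 26 coupled methyl ester
Product: 28 dihydroxy aldehyde acid, via acetal acid 27 (not isolated)
Conditions: LiOH·H2O, THF–H2O, rt; then 2 M HCl to pH 1, rt
Reagents that add atoms: lithium hydroxide, [Li+].[OH-] (carboxyl oxygen); water, O (formyl oxygen)
Why: Saponification is done while O3 is still an ether, so base cannot start a retro-aldol; acidifying the same solution then hydrolyses the acetonide and the dimethyl acetal, conditions under which the β-hydroxy aldehyde is stable and which are mild enough for the C7–C8 alkene.

Step 18
Reactants: 28 dihydroxy aldehyde acid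
Product: 29 target acid
Conditions: Ac2O, pyridine, CH2Cl2, 0 °C; H2O work-up
Reagents that add atoms: acetic anhydride, CC(=O)OC(C)=O
Why: Rate-selective acylation: the equatorial C2 hydroxyl reacts, whereas the axial C3 hydroxyl next to the quaternary C4 is too hindered without an acyl-transfer catalyst. Any mixed anhydride at C15 is hydrolysed on aqueous work-up.

## Compound list

1 | (S)-carvone, (5S)-2-methyl-5-(prop-1-en-2-yl)cyclohex-2-en-1-one | CC1=CC[C@@H](CC1=O)C(C)=C | starting material
2 | lithium cross-conjugated dienolate of 1 (O–Li on C1, C1=C6 and C2=C3) | [Li]OC1=C[C@@H](C(C)=C)CC=C1C | intermediate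
3 | 6-methylcarvone, (5S)-2,6-dimethyl-5-(prop-1-en-2-yl)cyclohex-2-en-1-one, C6 epimers (trans expected to predominate) | CC1C(=O)C(C)=CC[C@@H]1C(C)=C | intermediate
4 | tert-butyl bromoacetate | CC(C)(C)OC(=O)CBr | starting material
5 | lithium enolate of 3 (tetrasubstituted C1=C6) | [Li]OC1=C(C)[C@@H](C(C)=C)CC=C1C | intermediate
6 | tert-butyl 2-[(1R,6R)-1,3-dimethyl-2-oxo-6-(prop-1-en-2-yl)cyclohex-3-en-1-yl]acetate (acetate arm trans to isopropenyl) | CC(C)(C)OC(=O)C[C@@]1(C)C(=O)C(C)=CC[C@@H]1C(C)=C | intermediate
7 | tert-butyl 2-[(1R,2R,6R)-2-hydroxy-1,3-dimethyl-6-(prop-1-en-2-yl)cyclohex-3-en-1-yl]acetate (hydroxyl syn to the ring methyl on C1) | CC(C)(C)OC(=O)C[C@@]1(C)[C@H](O)C(C)=CC[C@@H]1C(C)=C | intermediate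
8 | tert-butyldimethylsilyl ether of 7 | CC(C)(C)OC(=O)C[C@@]1(C)[C@H](O[Si](C)(C)C(C)(C)C)C(C)=CC[C@@H]1C(C)=C | intermediate
9 | B-alkyl-9-BBN borane from 8 (boron on the terminal carbon of the former isopropenyl group, C4 epimers) | CC(C)(C)OC(=O)C[C@@]1(C)[C@H](O[Si](C)(C)C(C)(C)C)C(C)=CC[C@@H]1C(C)CB2C3CCCC2CCC3 | intermediate
10 | primary alcohol: 8 with the isopropenyl group replaced by 1-hydroxypropan-2-yl (C4 epimers) | CC(C)(C)OC(=O)C[C@@]1(C)[C@H](O[Si](C)(C)C(C)(C)C)C(C)=CC[C@@H]1C(C)CO | intermediate
11 | aldehyde: 8 with the isopropenyl group replaced by 1-oxopropan-2-yl (C4 epimers) | CC(C)(C)OC(=O)C[C@@]1(C)[C@H](O[Si](C)(C)C(C)(C)C)C(C)=CC[C@@H]1C(C)C=O | intermediate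
12 | formaldehyde | C=O | starting material
13 | hydroxymethyl aldehyde: C4 bearing methyl, hydroxymethyl and formyl (C4 epimers) | CC(C)(C)OC(=O)C[C@@]1(C)[C@H](O[Si](C)(C)C(C)(C)C)C(C)=CC[C@@H]1C(C)(CO)C=O | intermediate
14 | 1,3-diol ester: C4 bearing methyl and two hydroxymethyl groups, C10 bearing methyl and the tert-butyl acetate arm, C9 silyl ether | CC(C)(C)OC(=O)C[C@@]1(C)[C@H](O[Si](C)(C)C(C)(C)C)C(C)=CC[C@@H]1C(C)(CO)CO | intermediate
15 | triol: 14 with the ester reduced to 2-hydroxyethyl (C1–C2) | OCC[C@@]1(C)[C@H](O[Si](C)(C)C(C)(C)C)C(C)=CC[C@@H]1C(C)(CO)CO | intermediate
16 | ring B trialdehyde: cyclohexene (C7=C8, C8 methyl) with C9 silyl ether syn to the C10 methyl, C10 bearing methyl and formylmethyl, C5 bearing the 1,1-diformylethyl group, H5 anti to the C10 methyl | O=CC[C@@]1(C)[C@H](O[Si](C)(C)C(C)(C)C)C(C)=CC[C@@H]1C(C)(C=O)C=O | intermediate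
17 | trans-decalin cis-2,3-diol: 2-OH equatorial and 3-OH axial, both anti to the C10 methyl; C4 with equatorial methyl and axial formyl (C19) syn to the C10 methyl; C9 silyl ether; C7=C8 | O[C@H]1C[C@@]2(C)[C@H](O[Si](C)(C)C(C)(C)C)C(C)=CC[C@@H]2[C@](C)(C=O)[C@H]1O | intermediate
18 | 2,3-O-isopropylidene derivative of 17 (C19 formyl free) | CC1(C)O[C@H]2C[C@@]3(C)[C@H](O[Si](C)(C)C(C)(C)C)C(C)=CC[C@@H]3[C@](C)(C=O)[C@H]2O1 | intermediate
19 | 2,3-acetonide with C19 as dimethyl acetal, C9 silyl ether | CC1(C)O[C@H]2C[C@@]3(C)[C@H](O[Si](C)(C)C(C)(C)C)C(C)=CC[C@@H]3[C@](C)(C(OC)OC)[C@H]2O1 | intermediate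
20 | allylic alcohol: 19 with free C9 hydroxyl (syn to the C10 methyl) | CC1(C)O[C@H]2C[C@@]3(C)[C@H](O)C(C)=CC[C@@H]3[C@](C)(C(OC)OC)[C@H]2O1 | intermediate
21 | enone: C9 ketone conjugated with C7=C8, acetonide and C19 dimethyl acetal retained | CC1(C)O[C@H]2C[C@@]3(C)C(=O)C(C)=CC[C@@H]3[C@](C)(C(OC)OC)[C@H]2O1 | intermediate
22 | diene: exocyclic C9=C11 methylene conjugated with C7=C8 | CC1(C)O[C@H]2C[C@@]3(C)C(=C)C(C)=CC[C@@H]3[C@](C)(C(OC)OC)[C@H]2O1 | intermediate
23 | methyl hydrogen (R)-3-methylglutarate, (3R)-5-methoxy-3-methyl-5-oxopentanoic acid | OC(=O)C[C@@H](C)CC(=O)OC | starting material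
24 | methyl (3S)-4-iodo-3-methylbutanoate | IC[C@@H](C)CC(=O)OC | intermediate
25 | alkylborane: 9-BBN on C11, H9 anti and C11 syn to the C10 methyl | CC1(C)O[C@H]2C[C@@]3(C)[C@H](CB4C5CCCC4CCC5)C(C)=CC[C@@H]3[C@](C)(C(OC)OC)[C@H]2O1 | intermediate
26 | methyl (13R)-labd-7-en-15-oate bearing the 2,3-acetonide and the C19 dimethyl acetal (full skeleton, chain on C9 syn to the C10 methyl) | CC1(C)O[C@H]2C[C@@]3(C)[C@H](CC[C@@H](C)CC(=O)OC)C(C)=CC[C@@H]3[C@](C)(C(OC)OC)[C@H]2O1 | intermediate
27 | carboxylic acid of 26 (acetonide and acetal retained) | CC1(C)O[C@H]2C[C@@]3(C)[C@H](CC[C@@H](C)CC(=O)O)C(C)=CC[C@@H]3[C@](C)(C(OC)OC)[C@H]2O1 | intermediate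
28 | (2S,3R,4S,5S,9R,10S,13R)-2,3-dihydroxy-19-oxolabd-7-en-15-oic acid | O[C@H]1C[C@@]2(C)[C@H](CC[C@@H](C)CC(=O)O)C(C)=CC[C@@H]2[C@](C)(C=O)[C@H]1O | intermediate
29 | (2S,3R,4S,5S,9R,10S,13R)-2-acetoxy-3-hydroxy-19-oxolabd-7-en-15-oic acid | CC(=O)O[C@H]1C[C@@]2(C)[C@H](CC[C@@H](C)CC(=O)O)C(C)=CC[C@@H]2[C@](C)(C=O)[C@H]1O | target

## Step count and risks

Total: 18 steps. Longest linear sequence: 17 steps from (S)-carvone **1** (steps 1–14 and 16–18); the chain fragment needs one step (step 15).

**Step 10 (key step).** Three processes can fail.
- The choice between the two diastereotopic formyl groups may be poor or reversed. If samarium binds the spectator formyl as a third ligand, the spectator would be held gauche to O3 (equatorial), which works against the steric preference.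
- A third electron may reduce the remaining C19 formyl.
- The geminal dialdehyde of **16** may lose a formyl group, or condense with the enolisable C2 aldehyde, before reduction.

Fallback: the decision at C4 is taken out of the cyclisation. It sets out from diol **14**. Mono-alkylation through the dibutylstannylene acetal (Bu2SnO; then 4-methoxybenzyl chloride, CsF) is expected to give both C4-epimeric mono-ethers without useful selectivity, and they are separated. The mono-PMB ether F1, with the ether on the arm that becomes C19, is carried on; its C4 epimer F2 is returned to **14** with DDQ. LiAlH4 reduction of F1 gives diol F3. Double Swern oxidation gives dialdehyde F4, which has no geminal dialdehyde and only the two carbonyls meant to couple. SmI2 closes ring A to cis-diol PMB ether F5 under the same chair control. DDQ frees triol F6, and TEMPO/PhI(OAc)2 oxidises the primary C19 alcohol in preference to the two secondary ones, returning to the route at **17**.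

**Step 16.** Borane **25** and iodide **24** are both β-branched. Transmetallation may be slow enough that β-hydride elimination from the alkylpalladium, or protodeboronation, takes over.

Fallback: the C11–C12 bond is made as an alkene. Setting out from borane **25** (from diene **22**), oxidation with NaOH/H2O2 gives C11 alcohol F7 and Dess–Martin oxidation gives C11 aldehyde F8, handled cold because the C9 centre is α to the formyl and allylic. Iodide **24** and PPh3 give phosphonium iodide F9, whose ylide (NaHMDS, THF, −78 °C) converts F8 into (Z)-alkene F10. Diimide (2-nitrobenzenesulfonyl hydrazide, Et3N) then reduces the disubstituted C11=C12 bond and leaves the trisubstituted C7=C8 bond, returning at **26**.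

**Step 14.** The C9 carbonyl is flanked by the quaternary C10 and the substituted alkene. The ylide may act mainly as a base (γ-deprotonation to a dienolate), leaving the ketone unconverted.

Fallback: a Peterson sequence from enone **21**. The less basic, more nucleophilic Me3SiCH2Li/CeCl3 adds to the carbonyl to give β-hydroxysilane F11, and KH in THF eliminates it to diene **22**.

**Step 7.** The crossed Cannizzaro reduction of the hindered aldol **13** may lag behind retro-aldol loss of formaldehyde, or need base strength and time that begin to hydrolyse the ester or the silyl ether.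

Fallback: the two events are separated. Aldehyde **11** is hydroxymethylated with aqueous formaldehyde and catalytic K2CO3, aldol **13** is isolated, and NaBH4 reduces it to diol **14**. No new compound arises.

## Further compounds

F1 | step 10 | mono-(4-methoxybenzyl) ether of 14, ether on the arm that becomes C19 | CC(C)(C)OC(=O)C[C@@]1(C)[C@H](O[Si](C)(C)C(C)(C)C)C(C)=CC[C@@H]1[C@](C)(COCc2ccc(OC)cc2)CO
F2 | step 10 | C4 epimer of F1 | CC(C)(C)OC(=O)C[C@@]1(C)[C@H](O[Si](C)(C)C(C)(C)C)C(C)=CC[C@@H]1[C@@](C)(COCc2ccc(OC)cc2)CO
F3 | step 10 | diol from reduction of the ester of F1 | OCC[C@@]1(C)[C@H](O[Si](C)(C)C(C)(C)C)C(C)=CC[C@@H]1[C@](C)(COCc2ccc(OC)cc2)CO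
F4 | step 10 | dialdehyde (C2 and C3 formyl groups, C19 as PMB ether) | O=CC[C@@]1(C)[C@H](O[Si](C)(C)C(C)(C)C)C(C)=CC[C@@H]1[C@](C)(COCc2ccc(OC)cc2)C=O
F5 | step 10 | decalin cis-2,3-diol with C19 PMB ether | O[C@H]1C[C@@]2(C)[C@H](O[Si](C)(C)C(C)(C)C)C(C)=CC[C@@H]2[C@](C)(COCc3ccc(OC)cc3)[C@H]1O
F6 | step 10 | decalin 2,3,19-triol with C9 silyl ether | O[C@H]1C[C@@]2(C)[C@H](O[Si](C)(C)C(C)(C)C)C(C)=CC[C@@H]2[C@](C)(CO)[C@H]1O
F7 | step 16 | C11 primary alcohol (acetonide, C19 dimethyl acetal) | CC1(C)O[C@H]2C[C@@]3(C)[C@H](CO)C(C)=CC[C@@H]3[C@](C)(C(OC)OC)[C@H]2O1
F8 | step 16 | C11 aldehyde (acetonide, C19 dimethyl acetal) | CC1(C)O[C@H]2C[C@@]3(C)[C@H](C=O)C(C)=CC[C@@H]3[C@](C)(C(OC)OC)[C@H]2O1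
F9 | step 16 | [(2S)-4-methoxy-2-methyl-4-oxobutyl]triphenylphosphonium iodide | COC(=O)C[C@H](C)C[P+](c1ccccc1)(c1ccccc1)c1ccccc1.[I-]
F10 | step 16 | (11Z)-alkene methyl ester (acetonide, C19 dimethyl acetal) | CC1(C)O[C@H]2C[C@@]3(C)[C@H](/C=C\[C@@H](C)CC(=O)OC)C(C)=CC[C@@H]3[C@](C)(C(OC)OC)[C@H]2O1
F11 | step 14 | C9 tertiary alcohol bearing trimethylsilylmethyl (either C9 epimer) | CC1(C)O[C@H]2C[C@@]3(C)C(O)(C[Si](C)(C)C)C(C)=CC[C@@H]3[C@](C)(C(OC)OC)[C@H]2O1
F0 | step 7 | none | none
A1 | alternative 1 | ten-membered (Z,Z)-dienyl lactone (C4 carbonyl, ring oxygen on C2, C1=C10 and C7=C8, chain on C9 with silyl-protected C15 alcohol) | O=C1CC/C=C(C)\[C@@H](CC[C@@H](C)CCO[Si](c2ccccc2)(c2ccccc2)C(C)(C)C)/C(C)=C\[C@@H](C)O1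
A2 | alternative 1 | ring B acid with quaternary C10 (methyl, (E)-propenyl) and C4 carboxyl on C5 | C/C=C/[C@@]1(C)[C@H](CC[C@@H](C)CCO[Si](c2ccccc2)(c2ccccc2)C(C)(C)C)C(C)=CC[C@@H]1C(=O)O
A3 | alternative 2 | ring B aldehyde with exocyclic C10 methylene, chain on C9 (tert-butyl ester) and C4 bearing methyl, silyloxymethyl and formyl | C=C1[C@H](CC[C@@H](C)CC(=O)OC(C)(C)C)C(C)=CC[C@@H]1[C@](C)(CO[Si](C)(C)C(C)(C)C)C=O
A4 | alternative 2 | methyl vinyl ketone | CC(=O)C=C
A5 | alternative 2 | trans-decalin with C2 acetyl, C3 hydroxyl and C10 methyl | CC(=O)[C@H]1C[C@@]2(C)[C@H](CC[C@@H](C)CC(=O)OC(C)(C)C)C(C)=CC[C@@H]2[C@](C)(CO[Si](C)(C)C(C)(C)C)[C@H]1O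
A6 | alternative 3 | (R)-citronellol | CC(C)=CCC[C@@H](C)CCO
A7 | alternative 3 | (E)-diene C6–C9 with the chain and silyl-protected C15 alcohol | C=C/C(C)=C/CC[C@@H](C)CCO[Si](c1ccccc1)(c1ccccc1)C(C)(C)C
A8 | alternative 3 | ethyl (E)-3-methyl-4-oxobut-2-enoate | CCOC(=O)/C=C(\C)C=O
A9 | alternative 3 | ring B cycloadduct with C10 methyl and formyl and C5 ethoxycarbonyl | O=C[C@@]1(C)[C@H](CC[C@@H](C)CCO[Si](c2ccccc2)(c2ccccc2)C(C)(C)C)C(C)=CC[C@@H]1C(=O)OCC
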